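## Retrosynthetic overview

- The target is methyl 6α-acetoxylabda-8(17),12Z,14-trien-19-oate. The (12Z)-diene is cut at C13–C14 (Stille coupling of a (Z)-alkenyl iodide made from a C12 aldehyde); the C8 methylene and the 6α-acetate go back to the 8-ketal 6-ketone of a trans-decalin diester.
- Ring B is the only ring formed in the route. It is closed at C10–C9 by hydrogen-atom-transfer radical addition of a C10 methylene to a tethered C9=C11 enoate.
- Ring A is bought as a cyclohexenone. The strategy rests on its C4 (quaternary, CH3/CO2CH3)–C5(H)–C6(O) triad with C4 β to the C10 carbonyl. This is the imprint of methyl 1,4-addition to a 3-carbomethoxy enone followed by aldol at C5, which forms the C4–CH3 and C5–C6 bonds in one operation.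
- The C6–C12 aldehyde partner comes from monomethyl fumarate by allylsilane acylation, ketalisation and ozonolysis.

Key step: step 5

Remark on numbering and configuration: labdane numbering is used throughout, and the target is read from its SMILES as the (4S,5R,6S,9S,10R) isomer, i.e. 5α-H, 9α-H, 10β-CH3, axial 4β-CO2CH3 and equatorial 6α-OAc.
Remark on the catalyst: the enantiomer of the chiral NHC ligand in step 5 is assumed to be the one that delivers methyl to give (S)-C4.

## Route

Step 1
Reactants: 1 monomethyl fumarate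
Product: 2 methyl (E)-4-chloro-4-oxobut-2-enoate
Conditions: (COCl)2, DMF (cat.), CH2Cl2, 0 °C → rt
Reagents that add atoms: oxalyl chloride, ClC(=O)C(=O)Cl
Why: Acid chloride formation through the chloroiminium species from DMF and oxalyl chloride should proceed without touching the (E)-alkene or the ester.

Step 2
Reactants: 2 methyl (E)-4-chloro-4-oxobut-2-enoate, 3 allyltrimethylsilane
Product: 4 methyl (2E)-4-oxohepta-2,6-dienoate
Conditions: AlCl3 (1.1 equiv), CH2Cl2, −78 °C; cold aq. NaHCO3
Reagents that add atoms: none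
Why: Hosomi–Sakurai-type acylation, in which the allylsilane attacks the AlCl3-activated acyl chloride through its γ-carbon and loses the silyl group, should give the β,γ-unsaturated ketone, which is kept cold so that the skipped diene does not move into conjugation.

Step 3
Reactants: 4 methyl (2E)-4-oxohepta-2,6-dienoate
Product: 5 methyl (E)-3-[2-(prop-2-en-1-yl)-1,3-dioxolan-2-yl]prop-2-enoate
Conditions: Me3SiOCH2CH2OSiMe3, Me3SiOTf (cat.), CH2Cl2, −78 → −20 °C; pyridine quench
Reagents that add atoms: 1,2-bis(trimethylsilyloxy)ethane, C[Si](C)(C)OCCO[Si](C)(C)C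
Why: Noyori ketalisation runs at low temperature without a protic acid, so the ketone should be masked without migration of the allyl double bond or oxa-Michael addition to the enoate.

Step 4
Reactants: 5 methyl (E)-3-[2-(prop-2-en-1-yl)-1,3-dioxolan-2-yl]prop-2-enoate
Product: 7 methyl (E)-3-[2-(2-oxoethyl)-1,3-dioxolan-2-yl]prop-2-enoate, via ozonide 6 (not isolated)
Conditions: O3, CH2Cl2, −78 °C (Sudan Red 7B end point); PPh3, −78 °C → rt
Reagents that add atoms: ozone, [O-][O+]=O
Why: Chemoselective ozonolysis (Criegee mechanism) should cleave the electron-rich terminal alkene much faster than the electron-poor enoate, and PPh3 reduces the ozonide to the aldehyde.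

Step 5
Reactants: 8 methyl 3-oxocyclohex-1-ene-1-carboxylate, 9 dimethylzinc, 7 methyl (E)-3-[2-(2-oxoethyl)-1,3-dioxolan-2-yl]prop-2-enoate
Product: 12 methyl (1S,2R)-2-[(1R)-1-hydroxy-2-{2-[(E)-3-methoxy-3-oxoprop-1-en-1-yl]-1,3-dioxolan-2-yl}ethyl]-1-methyl-3-oxocyclohexane-1-carboxylate (anti-aldol adduct), via zinc enolate 10 (not isolated), via zinc aldolate 11 (not isolated)
Conditions: 9 (3 equiv), (CuOTf)2·C6H6 (2.5 mol%), chiral sulfonate-bearing imidazolinium salt (bidentate NHC precursor, 5 mol%), t-BuOMe, −30 °C; then 7, −78 → −40 °C; aq. NH4Cl, −40 °C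
Reagents that add atoms: none
Why: A chiral NHC–copper methyl species formed by zinc-to-copper transmetalation adds methyl 1,4 to 8 at C4, the ester-bearing carbon β to the ketone, and returns the enolate to zinc as the regiodefined C10–O/C5 zinc enolate 10; the closest known reaction type is the copper-catalysed asymmetric conjugate addition of dialkylzinc reagents to cyclic γ-keto enoates with aldol trapping of the zinc enolate. No ring is closed; the step forms the C4–CH3 and C5–C6 bonds. C4 (S) is set by ligand-controlled enantioface selection in the methyl transfer. C5 (R) is set when the aldehyde binds the enolate face anti to the pseudoaxial C4 methyl, the better σ-donor and bulkier group, with the flat ester pseudoequatorial, so that C6 ends up cis to the ester. C6 (R, the anti-aldol epimer) should follow from the chair Zimmerman–Traxler transition state of the ring-locked (E)-enolate, and because C6 passes through the 6-ketone at step 9 either carbinol epimer is usable. The step needs 1,4- over 1,2-methylation, secured by the copper catalyst and the doubly activated C4=C5 bond, and aldehyde over enoate addition, secured by the far higher electrophilicity of the aldehyde at −78 °C; the cold quench keeps the zinc aldolate from retro-aldol cleavage or lactonisation onto the C4 ester.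

Step 6
Reactants: 12 anti-aldol adduct
Product: 13 methyl (1S,2R)-2-[(1R)-2-{2-[(E)-3-methoxy-3-oxoprop-1-en-1-yl]-1,3-dioxolan-2-yl}-1-(triethylsilyloxy)ethyl]-1-methyl-3-oxocyclohexane-1-carboxylate
Conditions: Et3SiOTf, 2,6-lutidine, CH2Cl2, −78 °C
Reagents that add atoms: triethylsilyl triflate, CC[Si](CC)(CC)OS(=O)(=O)C(F)(F)F
Why: Silylation of the hindered β-hydroxy ketone with a silyl triflate and a non-nucleophilic base should block retro-aldol cleavage and lactonisation during the next step.

Step 7
Reactants: 13 triethylsilyl ether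
Product: 14 methyl (1S,2R)-2-[(1R)-2-{2-[(E)-3-methoxy-3-oxoprop-1-en-1-yl]-1,3-dioxolan-2-yl}-1-(triethylsilyloxy)ethyl]-1-methyl-3-methylidenecyclohexane-1-carboxylate
Conditions: Zn, CH2Br2, TiCl4, THF/CH2Cl2, 0 °C → rt
Reagents that add atoms: dibromomethane, BrCBr
Why: Lombardo methylenation with the non-basic gem-dizinc/titanium reagent should convert the hindered, enolisable C10 ketone into the exocyclic alkene without epimerising C5, eliminating the β-silyloxy group or touching the esters.

Step 8
Reactants: 14 C10-methylidene silyl ether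
Product: 15 methyl (1S,2R)-2-[(1R)-1-hydroxy-2-{2-[(E)-3-methoxy-3-oxoprop-1-en-1-yl]-1,3-dioxolan-2-yl}ethyl]-1-methyl-3-methylidenecyclohexane-1-carboxylate
Conditions: HF·pyridine, pyridine, THF, 0 °C
Reagents that add atoms: none
Why: Fluoride cleavage of the triethylsilyl ether under pyridine buffering should leave the dioxolane intact, and the homoallylic alcohol is oxidised at once so that it does not lactonise onto the C4 ester.

Step 9
Reactants: 15 homoallylic alcohol
Product: 16 methyl (1S,2R)-2-(2-{2-[(E)-3-methoxy-3-oxoprop-1-en-1-yl]-1,3-dioxolan-2-yl}acetyl)-1-methyl-3-methylidenecyclohexane-1-carboxylate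
Conditions: Dess–Martin periodinane, NaHCO3, CH2Cl2, 0 °C
Reagents that add atoms: none
Why: Buffered Dess–Martin oxidation should give the β,γ-unsaturated 6-ketone without moving the C10 double bond, and it removes the C6 stereocentre so that both aldol epimers converge here.

Step 10
Reactants: 16 β,γ-unsaturated 6-ketone
Product: 17 dimethyl 8,8-(ethylenedioxy)-6-oxo-13,14,15,16,17-pentanorlabdane-12,19-dioate (trans-decalin; 5α-H, 9α-H, 10β-CH3, 4β-CO2CH3)
Conditions: Fe(acac)3 (30 mol%), PhSiH3, EtOH/HOCH2CH2OH (5:1), 60 °C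
Reagents that add atoms: none
Why: Iron-hydride hydrogen-atom transfer to the electron-rich C10 methylene gives the tertiary C10 radical, which should close ring B by 6-exo-trig Giese addition to C9 of the enoate through a chair transition state with the tether equatorial on ring A (axial attack would run into the axial C4 ester), placing the new 10β-methyl trans to H-5 and the C9 side chain equatorial before the α-ester radical is reduced and protonated.

Step 11
Reactants: 17 bicyclic 6-ketone
Product: 18 dimethyl 8,8-(ethylenedioxy)-6α-hydroxy-13,14,15,16,17-pentanorlabdane-12,19-dioate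
Conditions: SmI2 (2.5 equiv), H2O, THF, 0 °C
Reagents that add atoms: none
Why: Single-electron (ketyl) reduction with SmI2 and water, the counterpart of a dissolving-metal reduction, is expected to give the thermodynamically preferred equatorial 6α-alcohol because the small proton donor can reach C6 on the hindered β-face, while the esters and the ketal are inert.

Step 12
Reactants: 18 6α-alcohol ketal
Product: 19 dimethyl 6α-hydroxy-8-oxo-13,14,15,16,17-pentanorlabdane-12,19-dioate
Conditions: HCl (1 M aq.), THF, rt
Reagents that add atoms: water, O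
Why: Acid-catalysed ketal hydrolysis should free the C8 ketone, C9 (now α to it) can settle into the equatorial 9β side chain, and the equatorial β-hydroxyl should not eliminate under these mild conditions.

Step 13
Reactants: 19 β-hydroxy ketone
Product: 20 dimethyl 6α-hydroxy-13,14,15,16-tetranorlabd-8(17)-ene-12,19-dioate
Conditions: Zn, CH2Br2, TiCl4, THF/CH2Cl2, 0 °C → rt
Reagents that add atoms: dibromomethane, BrCBr
Why: Lombardo methylenation of the hindered C8 ketone under non-basic conditions should avoid retro-aldol cleavage or dehydration of the β-hydroxy ketone and leave both esters untouched.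

Step 14
Reactants: 20 hydroxy diester
Product: 21 methyl 6α-hydroxy-12-oxo-13,14,15,16-tetranorlabd-8(17)-en-19-oate
Conditions: i-Bu2AlH (2.2 equiv), CH2Cl2, −78 °C; aq. potassium sodium tartrate
Reagents that add atoms: none
Why: Partial reduction with i-Bu2AlH at −78 °C should stop at the aluminium hemiacetal of the unhindered C12 ester, which gives the aldehyde on work-up, while the axial neopentyl C19 ester reacts far more slowly.

Step 15
Reactants: 21 C12 aldehyde
Product: 22 methyl (12Z)-6α-hydroxy-13-iodo-14,15-dinorlabda-8(17),12-dien-19-oate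
Conditions: EtPPh3I, n-BuLi, THF, 0 °C; I2, −78 °C; NaN(SiMe3)2, −20 °C; then 21, −78 → −20 °C
Reagents that add atoms: ethyltriphenylphosphonium iodide, CC[P+](c1ccccc1)(c1ccccc1)c1ccccc1.[I-]; iodine, II
Why: Stork–Zhao-type Wittig olefination with the α-iodo ylide Ph3P=C(I)CH3 should give the (Z)-2-iodoalkene, with iodine cis to C11, under kinetic control through the cis-oxaphosphetane.

Step 16
Reactants: 22 (Z)-alkenyl iodide alcohol
Product: 23 methyl (12Z)-6α-acetoxy-13-iodo-14,15-dinorlabda-8(17),12-dien-19-oate
Conditions: Ac2O, DMAP, Et3N, CH2Cl2, rt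
Reagents that add atoms: acetic anhydride, CC(=O)OC(C)=O
Why: DMAP-catalysed acylation should esterify the equatorial secondary 6α-alcohol without affecting the alkenyl iodide.

Step 17
Reactants: 23 (Z)-alkenyl iodide acetate
Product: 24 methyl 6α-acetoxylabda-8(17),12Z,14-trien-19-oate (target)
Conditions: CH2=CHSnBu3, Pd(PPh3)4 (5 mol%), CuI (10 mol%), CsF, DMF, 45 °C
Reagents that add atoms: tributyl(vinyl)stannane, C=C[Sn](CCCC)(CCCC)CCCC
Why: Stille cross-coupling proceeds with retention of alkene geometry, so the vinyl group should end up cis to C11 and give the (12Z)-diene under neutral conditions that spare the acetate and the exocyclic alkene.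

## Compound list

1 | monomethyl fumarate, (E)-4-methoxy-4-oxobut-2-enoic acid | COC(=O)/C=C/C(=O)O | starting material
2 | methyl (E)-4-chloro-4-oxobut-2-enoate | COC(=O)/C=C/C(=O)Cl | intermediate
3 | allyltrimethylsilane | C=CC[Si](C)(C)C | starting material
4 | methyl (2E)-4-oxohepta-2,6-dienoate | COC(=O)/C=C/C(=O)CC=C | intermediate
5 | methyl (E)-3-[2-(prop-2-en-1-yl)-1,3-dioxolan-2-yl]prop-2-enoate | COC(=O)/C=C/C1(CC=C)OCCO1 | intermediate
6 | ozonide of 5 at the terminal alkene, methyl (E)-3-{2-[(1,2,4-trioxolan-3-yl)methyl]-1,3-dioxolan-2-yl}prop-2-enoate (not isolated) | COC(=O)/C=C/C1(CC2OCOO2)OCCO1 | intermediate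
7 | methyl (E)-3-[2-(2-oxoethyl)-1,3-dioxolan-2-yl]prop-2-enoate | COC(=O)/C=C/C1(CC=O)OCCO1 | intermediate
8 | methyl 3-oxocyclohex-1-ene-1-carboxylate | COC(=O)C1=CC(=O)CCC1 | starting material
9 | dimethylzinc | C[Zn]C | starting material
10 | methylzinc enolate, methyl (1S)-1-methyl-3-[(methylzincio)oxy]cyclohex-2-ene-1-carboxylate (not isolated) | COC(=O)[C@@]1(C)CCCC(O[Zn]C)=C1 | intermediate
11 | methylzinc aldolate of 12 (not isolated) | COC(=O)/C=C/C1(OCCO1)C[C@@H](O[Zn]C)[C@@H]2C(=O)CCC[C@]2(C)C(=O)OC | intermediate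
12 | methyl (1S,2R)-2-[(1R)-1-hydroxy-2-{2-[(E)-3-methoxy-3-oxoprop-1-en-1-yl]-1,3-dioxolan-2-yl}ethyl]-1-methyl-3-oxocyclohexane-1-carboxylate (anti-aldol; labdane C4 S, C5 R, C6 R) | COC(=O)/C=C/C1(OCCO1)C[C@@H](O)[C@@H]2C(=O)CCC[C@]2(C)C(=O)OC | intermediate
13 | triethylsilyl ether of 12 | COC(=O)/C=C/C1(OCCO1)C[C@@H](O[Si](CC)(CC)CC)[C@@H]2C(=O)CCC[C@]2(C)C(=O)OC | intermediate
14 | methyl (1S,2R)-2-[(1R)-2-{2-[(E)-3-methoxy-3-oxoprop-1-en-1-yl]-1,3-dioxolan-2-yl}-1-(triethylsilyloxy)ethyl]-1-methyl-3-methylidenecyclohexane-1-carboxylate | COC(=O)/C=C/C1(OCCO1)C[C@@H](O[Si](CC)(CC)CC)[C@@H]2C(=C)CCC[C@]2(C)C(=O)OC | intermediate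
15 | methyl (1S,2R)-2-[(1R)-1-hydroxy-2-{2-[(E)-3-methoxy-3-oxoprop-1-en-1-yl]-1,3-dioxolan-2-yl}ethyl]-1-methyl-3-methylidenecyclohexane-1-carboxylate | COC(=O)/C=C/C1(OCCO1)C[C@@H](O)[C@@H]2C(=C)CCC[C@]2(C)C(=O)OC | intermediate
16 | methyl (1S,2R)-2-(2-{2-[(E)-3-methoxy-3-oxoprop-1-en-1-yl]-1,3-dioxolan-2-yl}acetyl)-1-methyl-3-methylidenecyclohexane-1-carboxylate | COC(=O)/C=C/C1(OCCO1)CC(=O)[C@@H]2C(=C)CCC[C@]2(C)C(=O)OC | intermediate
17 | dimethyl 8,8-(ethylenedioxy)-6-oxo-13,14,15,16,17-pentanorlabdane-12,19-dioate (trans-decalin; 5α-H, 9α-H, 10β-CH3, 4β-CO2CH3) | COC(=O)C[C@H]1C3(OCCO3)CC(=O)[C@@H]2[C@]1(C)CCC[C@]2(C)C(=O)OC | intermediate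
18 | dimethyl 8,8-(ethylenedioxy)-6α-hydroxy-13,14,15,16,17-pentanorlabdane-12,19-dioate | COC(=O)C[C@H]1C3(OCCO3)C[C@H](O)[C@@H]2[C@]1(C)CCC[C@]2(C)C(=O)OC | intermediate
19 | dimethyl 6α-hydroxy-8-oxo-13,14,15,16,17-pentanorlabdane-12,19-dioate | COC(=O)C[C@H]1C(=O)C[C@H](O)[C@@H]2[C@]1(C)CCC[C@]2(C)C(=O)OC | intermediate
20 | dimethyl 6α-hydroxy-13,14,15,16-tetranorlabd-8(17)-ene-12,19-dioate | COC(=O)C[C@H]1C(=C)C[C@H](O)[C@@H]2[C@]1(C)CCC[C@]2(C)C(=O)OC | intermediate
21 | methyl 6α-hydroxy-12-oxo-13,14,15,16-tetranorlabd-8(17)-en-19-oate | O=CC[C@H]1C(=C)C[C@H](O)[C@@H]2[C@]1(C)CCC[C@]2(C)C(=O)OC | intermediate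
22 | methyl (12Z)-6α-hydroxy-13-iodo-14,15-dinorlabda-8(17),12-dien-19-oate | I/C(C)=C\C[C@H]1C(=C)C[C@H](O)[C@@H]2[C@]1(C)CCC[C@]2(C)C(=O)OC | intermediate
23 | methyl (12Z)-6α-acetoxy-13-iodo-14,15-dinorlabda-8(17),12-dien-19-oate | I/C(C)=C\C[C@H]1C(=C)C[C@H](OC(C)=O)[C@@H]2[C@]1(C)CCC[C@]2(C)C(=O)OC | intermediate
24 | methyl (4S,5R,6S,9S,10R)-6-acetoxylabda-8(17),12Z,14-trien-19-oate (CNP0212193.2) | C=C/C(C)=C\C[C@H]1C(=C)C[C@H](OC(C)=O)[C@@H]2[C@]1(C)CCC[C@]2(C)C(=O)OC | target

## Step count and risks

Total step count: 17. Longest linear sequence: 17 steps (1 → 24 through aldehyde 7); 13 steps from enone 8.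

The three steps most likely to fail:

**Step 5 (key step).** The hindered zinc enolate may deprotonate the enolisable aldehyde or add slowly, and the zinc aldolate may revert or lactonise, so conversion and facial control at C5 could be lost. The fallback sets out from zinc enolate 10 and separates enolate formation from the aldol. The enolate is captured with Me3SiCl/Et3N as the isolable silyl enol ether methyl (1S)-1-methyl-3-(trimethylsilyloxy)cyclohex-2-ene-1-carboxylate F1. MeLi in THF at 0 °C then releases the lithium enolate F2, which should add to 7 at −78 °C within minutes through the same chair transition state to give the lithium aldolate F3. A cold aq. NH4Cl quench comes back to the route at 12.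

**Step 10.** Ring B may close through the axial face of the C10 radical and give the cis ring fusion, or the exocyclic double bond may drift into conjugation with the 6-ketone before hydrogen-atom transfer. The fallback sets out from 16 and fixes C6 before ring closure, so that the C6 substituent steers the fusion. Felkin–Anh reduction with Li(s-Bu)3BH in THF at −78 °C, with hydride anti to the quaternary C4, should give the (6S) homoallylic alcohol F4. Silylation with Et3SiOTf/2,6-lutidine gives the silyl ether F5. The same Fe(acac)3/PhSiH3 cyclisation is then run on F5: the silyloxy group is equatorial only in the trans-decalin chair transition state and axial against the C10 methyl and the ketal oxygen in the cis one, so the bicyclic 6α-silyl ether F6 is expected. HF·pyridine comes back to the route at 18 and makes step 11 unnecessary.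

**Step 11.** The C6 organosamarium may be protonated from the open α-face, or the ketyl may chelate to the axial ketal oxygen, giving the axial 6β-alcohol, which would lactonise onto the C19 ester. The fallback sets out from 17 and uses a dissolving-metal reduction under thermodynamic control. The unhindered C12 ester is saponified selectively with LiOH in THF/H2O to the keto acid F7. Lithium in liquid NH3/THF at −78 °C followed by NH4Cl should then reduce the ketone to the equatorial alcohol, with the C12 carboxylate inert and the hindered C19 ester exposed only briefly, giving the hydroxy acid F8. Me3SiCHN2 in MeOH/toluene comes back to the route at 18.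

Further compounds
F1 | step 5 | methyl (1S)-1-methyl-3-(trimethylsilyloxy)cyclohex-2-ene-1-carboxylate | COC(=O)[C@@]1(C)CCCC(O[Si](C)(C)C)=C1
F2 | step 5 | lithium enolate, methyl (1S)-3-(lithiooxy)-1-methylcyclohex-2-ene-1-carboxylate | COC(=O)[C@@]1(C)CCCC(O[Li])=C1
F3 | step 5 | lithium aldolate of 12 | COC(=O)/C=C/C1(OCCO1)C[C@@H](O[Li])[C@@H]2C(=O)CCC[C@]2(C)C(=O)OC
F4 | step 10 | methyl (1S,2R)-2-[(1S)-1-hydroxy-2-{2-[(E)-3-methoxy-3-oxoprop-1-en-1-yl]-1,3-dioxolan-2-yl}ethyl]-1-methyl-3-methylidenecyclohexane-1-carboxylate | COC(=O)/C=C/C1(OCCO1)C[C@H](O)[C@@H]2C(=C)CCC[C@]2(C)C(=O)OC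
F5 | step 10 | triethylsilyl ether of F4 | COC(=O)/C=C/C1(OCCO1)C[C@H](O[Si](CC)(CC)CC)[C@@H]2C(=C)CCC[C@]2(C)C(=O)OC
F6 | step 10 | dimethyl 8,8-(ethylenedioxy)-6α-(triethylsilyloxy)-13,14,15,16,17-pentanorlabdane-12,19-dioate | COC(=O)C[C@H]1C3(OCCO3)C[C@H](O[Si](CC)(CC)CC)[C@@H]2[C@]1(C)CCC[C@]2(C)C(=O)OC
F7 | step 11 | 8,8-(ethylenedioxy)-19-methoxy-6,19-dioxo-13,14,15,16,17-pentanorlabdan-12-oic acid | OC(=O)C[C@H]1C3(OCCO3)CC(=O)[C@@H]2[C@]1(C)CCC[C@]2(C)C(=O)OC
F8 | step 11 | 8,8-(ethylenedioxy)-6α-hydroxy-19-methoxy-19-oxo-13,14,15,16,17-pentanorlabdan-12-oic acid | OC(=O)C[C@H]1C3(OCCO3)C[C@H](O)[C@@H]2[C@]1(C)CCC[C@]2(C)C(=O)OC
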